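**Retrosynthetic overview**

1. The O1' isovalerate and the O5/O8 MOM ethers are handled last, around quinone 16, in which C1' is carried as a TBS ether.
2. Ring B (C1, C2, C3, C4, C4a, C8a) is closed last by a Dötz benzannulation with oxidative work-up: C4 is the carbene carbon of aryl complex 13, C1 a CO ligand, and C2–C3 the terminal alkyne 7.
3. Enabling feature: ring B carries para carbonyls at C1/C4, one substituent at C2 and H at C3, and ring A (C5–C8) is symmetric through O5/O8, so either alkyne orientation gives the same quinone.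
4. Alkyne 7 comes from 3-(trimethylsilyl)propynal: a Brown allylation sets C1' as S and a cross-metathesis installs the isopropylidene end.
5. Ring order: ring A is bought as hydroquinone, ring B is formed in step 7.

Key step: step 7

Assumption: the allylborane made from (+)-α-pinene (sold as (−)-Ipc2B(allyl), oxidised to (1R,2R,3R,5S)-isopinocampheol) is taken to attack the alkynal on the face it attacks benzaldehyde, which corresponds to the (S)-carbinol.

**Route**

Step 1
Reactants: 1 3-(trimethylsilyl)prop-2-ynal; 2 (−)-B-allyldiisopinocampheylborane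
Product: 3 (S)-1-(trimethylsilyl)hex-5-en-1-yn-3-ol
Conditions: Et2O, −78 °C; then NaBO3·4H2O, THF/H2O, rt
Reagents that add atoms: none
Why: Brown allylboration through a closed chair six-membered transition state, in which the isopinocampheyl groups of 2 choose the aldehyde face and should set C3 (the later C1') as S, the alkynyl group taking the place and CIP rank that phenyl has in the benzaldehyde case.

Step 2
Reactants: 3 (S)-1-(trimethylsilyl)hex-5-en-1-yn-3-ol
Product: 4 (S)-tert-butyldimethyl{[1-(trimethylsilyl)hex-5-en-1-yn-3-yl]oxy}silane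
Conditions: TBSCl, imidazole, DMF, rt
Reagents that add atoms: tert-butyldimethylsilyl chloride, CC(C)(C)[Si](C)(C)Cl
Why: imidazole-promoted O-silylation of a secondary alcohol, which does not touch the stereocentre.

Step 3
Reactants: 4 (S)-tert-butyldimethyl{[1-(trimethylsilyl)hex-5-en-1-yn-3-yl]oxy}silane; 5 2-methylbut-2-ene
Product: 6 (S)-tert-butyldimethyl{[6-methyl-1-(trimethylsilyl)hept-5-en-1-yn-3-yl]oxy}silane
Conditions: second-generation Grubbs catalyst RuCl2(=CHPh)(H2IMes)(PCy3) (5 mol%), 2-methylbut-2-ene/CH2Cl2, 35 °C
Reagents that add atoms: none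
Why: olefin cross-metathesis with excess 2-methylbut-2-ene should turn the vinyl end into the isopropylidene end with loss of propene, while the silyl-capped alkyne next to the OTBS group is a poor enyne-metathesis partner.

Step 4
Reactants: 6 (S)-tert-butyldimethyl{[6-methyl-1-(trimethylsilyl)hept-5-en-1-yn-3-yl]oxy}silane
Product: 7 (S)-tert-butyldimethyl[(6-methylhept-5-en-1-yn-3-yl)oxy]silane
Conditions: K2CO3 (cat.), MeOH, rt
Reagents that add atoms: none
Why: base-catalysed methanolysis of the alkynyl C–Si bond (protodesilylation), to which the secondary TBS ether is stable.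

Step 5
Reactants: 8 hydroquinone
Product: 9 1,4-bis(methoxymethoxy)benzene
Conditions: NaH, MOMCl, DMF, 0 °C → rt
Reagents that add atoms: chloromethyl methyl ether, COCCl
Why: Williamson O-alkylation of the bis-phenoxide.

Step 6
Reactants: 9 1,4-bis(methoxymethoxy)benzene; 10 chromium hexacarbonyl
Product: 13 pentacarbonyl{[2,5-bis(methoxymethoxy)phenyl](methoxy)methylidene}chromium, via aryllithium 11 (not isolated), via lithium acylchromate 12 (not isolated)
Conditions: n-BuLi, THF, 0 °C; Cr(CO)6, 0 °C → rt; then Me3OBF4, CH2Cl2, 0 °C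
Reagents that add atoms: trimethyloxonium tetrafluoroborate, C[O+](C)C.F[B-](F)(F)F
Why: MOM-directed ortho-lithiation, addition of the aryllithium to a CO ligand and O-methylation of the acyl chromate, which is the Fischer synthesis of an aryl(methoxy)carbene complex of zerovalent chromium.

Step 7
Reactants: 13 pentacarbonyl{[2,5-bis(methoxymethoxy)phenyl](methoxy)methylidene}chromium; 7 (S)-tert-butyldimethyl[(6-methylhept-5-en-1-yn-3-yl)oxy]silane
Product: 16 (S)-2-[1-(tert-butyldimethylsilyloxy)-4-methylpent-3-en-1-yl]-5,8-bis(methoxymethoxy)naphthalene-1,4-dione, via chromium-bound naphthol 14 (not isolated), via free naphthol 15 (not isolated)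
Conditions: 7 (1.5 equiv), THF, 50 °C; then (NH4)2Ce(NO3)6, MeCN/H2O, 0 °C
Reagents that add atoms: water, O
Why: Thermal loss of one CO from 13 lets alkyne 7 coordinate and insert into the Cr=C bond, a CO ligand then inserts to give an η4-vinylketene, and 6π-electrocyclic closure onto the only free ortho carbon of the aryl group followed by tautomerisation gives the chromium-bound naphthol 14, which tetravalent cerium demetalates to 15 and oxidatively demethylates to quinone 16 with the C4 oxygen coming from water. The closest known reaction type is the Dötz benzannulation of aryl(methoxy)carbene complexes of zerovalent chromium with terminal alkynes, propargylic silyl ethers included, followed by oxidative work-up to 1,4-naphthoquinones. Ring B is closed by three new C–C bonds (C4–C3, C2–C1 and C1–C8a), the last in a 6π-electrocyclisation of the arene-conjugated vinylketene, a formal [3+2+1] assembly. No new stereocentre is formed, and C1' should stay S because it takes no part in the bond changes, its silyl ether is a poor leaving group and the 1,5-enyne spacing rules out intramolecular cyclopropanation by the vinylcarbene. The step needs phenol formation to win over the cyclobutenone and indene channels, which THF, an excess of terminal alkyne and a moderate temperature favour, and it needs the oxidation to take place in ring B, which is secured because only ring B is a free p-methoxyphenol. The orientation of alkyne insertion does not matter, since the O5/O8 symmetry of ring A makes both regioisomeric naphthols give the same quinone.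

Step 8
Reactants: 16 (S)-2-[1-(tert-butyldimethylsilyloxy)-4-methylpent-3-en-1-yl]-5,8-bis(methoxymethoxy)naphthalene-1,4-dione
Product: 17 (S)-2-(1-hydroxy-4-methylpent-3-en-1-yl)-5,8-bis(methoxymethoxy)naphthalene-1,4-dione
Conditions: HF·pyridine, pyridine/THF, 0 °C → rt
Reagents that add atoms: none
Why: fluoride-mediated Si–O cleavage under acidic buffering, which avoids base-induced enolisation of C1'–H (the vinylogous α-position of the quinone), so the configuration should be kept.

Step 9
Reactants: 17 (S)-2-(1-hydroxy-4-methylpent-3-en-1-yl)-5,8-bis(methoxymethoxy)naphthalene-1,4-dione; 18 3-methylbutanoic acid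
Product: 19 (S)-1-[5,8-bis(methoxymethoxy)-1,4-dioxo-1,4-dihydronaphthalen-2-yl]-4-methylpent-3-en-1-yl 3-methylbutanoate
Conditions: DCC, DMAP (cat.), CH2Cl2, 0 °C → rt
Reagents that add atoms: none
Why: Steglich esterification, an acylation on oxygen that leaves the C1'–O bond intact and so retains the configuration.

Step 10
Reactants: 19 (S)-1-[5,8-bis(methoxymethoxy)-1,4-dioxo-1,4-dihydronaphthalen-2-yl]-4-methylpent-3-en-1-yl 3-methylbutanoate
Product: 20 isovalerylalkannin
Conditions: TFA, CH2Cl2, 0 °C; pH 7 buffer work-up
Reagents that add atoms: none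
Why: acid-catalysed cleavage of the two aryl MOM acetals, which should be fast because each peri quinone carbonyl makes the aryl oxygen a good leaving group and hydrogen-bonds the freed phenol, while the ester, the olefin and C1' should survive short exposure at 0 °C.

**Compound list**

1 | 3-(trimethylsilyl)prop-2-ynal | C[Si](C)(C)C#CC=O | starting material
2 | (−)-B-allyldiisopinocampheylborane, (−)-Ipc2B(allyl), from (+)-α-pinene | C=CCB([C@@H]1C[C@@H]2C[C@H]([C@H]1C)C2(C)C)[C@@H]1C[C@@H]2C[C@H]([C@H]1C)C2(C)C | starting material
3 | (S)-1-(trimethylsilyl)hex-5-en-1-yn-3-ol | C=CC[C@H](O)C#C[Si](C)(C)C | intermediate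
4 | (S)-tert-butyldimethyl{[1-(trimethylsilyl)hex-5-en-1-yn-3-yl]oxy}silane | C=CC[C@H](O[Si](C)(C)C(C)(C)C)C#C[Si](C)(C)C | intermediate
5 | 2-methylbut-2-ene | CC=C(C)C | starting material
6 | (S)-tert-butyldimethyl{[6-methyl-1-(trimethylsilyl)hept-5-en-1-yn-3-yl]oxy}silane | CC(C)=CC[C@H](O[Si](C)(C)C(C)(C)C)C#C[Si](C)(C)C | intermediate
7 | (S)-tert-butyldimethyl[(6-methylhept-5-en-1-yn-3-yl)oxy]silane | CC(C)=CC[C@H](O[Si](C)(C)C(C)(C)C)C#C | intermediate
8 | hydroquinone | Oc1ccc(O)cc1 | starting material
9 | 1,4-bis(methoxymethoxy)benzene | COCOc1ccc(OCOC)cc1 | intermediate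
10 | chromium hexacarbonyl, Cr(CO)6 | O=C=[Cr](=C=O)(=C=O)(=C=O)(=C=O)=C=O | starting material
11 | [2,5-bis(methoxymethoxy)phenyl]lithium (not isolated) | [Li]c1cc(OCOC)ccc1OCOC | intermediate
12 | lithium pentacarbonyl[2,5-bis(methoxymethoxy)benzoyl]chromate (not isolated) | [Li+].[O-]C(=[Cr](=C=O)(=C=O)(=C=O)(=C=O)=C=O)c1cc(OCOC)ccc1OCOC | intermediate
13 | pentacarbonyl{[2,5-bis(methoxymethoxy)phenyl](methoxy)methylidene}chromium | COC(=[Cr](=C=O)(=C=O)(=C=O)(=C=O)=C=O)c1cc(OCOC)ccc1OCOC | intermediate
14 | tricarbonylchromium complex of naphthol 15, η6-bound at ring B, written as arene plus Cr(CO)3 fragment (not isolated) | CC(C)=CC[C@H](O[Si](C)(C)C(C)(C)C)c1cc(OC)c2c(OCOC)ccc(OCOC)c2c1O.O=C=[Cr](=C=O)=C=O | intermediate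
15 | (S)-2-[1-(tert-butyldimethylsilyloxy)-4-methylpent-3-en-1-yl]-4-methoxy-5,8-bis(methoxymethoxy)naphthalen-1-ol (not isolated) | CC(C)=CC[C@H](O[Si](C)(C)C(C)(C)C)c1cc(OC)c2c(OCOC)ccc(OCOC)c2c1O | intermediate
16 | (S)-2-[1-(tert-butyldimethylsilyloxy)-4-methylpent-3-en-1-yl]-5,8-bis(methoxymethoxy)naphthalene-1,4-dione | CC(C)=CC[C@H](O[Si](C)(C)C(C)(C)C)C1=CC(=O)c2c(OCOC)ccc(OCOC)c2C1=O | intermediate
17 | (S)-2-(1-hydroxy-4-methylpent-3-en-1-yl)-5,8-bis(methoxymethoxy)naphthalene-1,4-dione | CC(C)=CC[C@H](O)C1=CC(=O)c2c(OCOC)ccc(OCOC)c2C1=O | intermediate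
18 | 3-methylbutanoic acid (isovaleric acid) | CC(C)CC(=O)O | starting material
19 | (S)-1-[5,8-bis(methoxymethoxy)-1,4-dioxo-1,4-dihydronaphthalen-2-yl]-4-methylpent-3-en-1-yl 3-methylbutanoate | CC(C)=CC[C@H](OC(=O)CC(C)C)C1=CC(=O)c2c(OCOC)ccc(OCOC)c2C1=O | intermediate
20 | isovalerylalkannin, (S)-1-(5,8-dihydroxy-1,4-dioxo-1,4-dihydronaphthalen-2-yl)-4-methylpent-3-en-1-yl 3-methylbutanoate | CC(C)=CC[C@H](OC(=O)CC(C)C)C1=CC(=O)c2c(O)ccc(O)c2C1=O | target

**Step count and risks**

Total step count: 10. Longest linear sequence: 8 steps (steps 1, 2, 3, 4, 7, 8, 9, 10).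

Steps most likely to fail:

1. Step 7. The vinylketene intermediate may leak into the cyclobutenone or indene channels, or the chromium-bound naphthol may ionise at the propargylic C–O bond and erode C1'. The fallback sets out from 13 and 7 and comes back at 15 and so at 16. The two are combined in MeCN at 45 °C, a solvent that drives aryl carbene complexes towards 4π-closure of the vinylketene, and the chromium residues are destroyed with air. This should give the cyclobutenone 4-[2,5-bis(methoxymethoxy)phenyl]-2-[(S)-1-(tert-butyldimethylsilyloxy)-4-methylpent-3-en-1-yl]-4-methoxycyclobut-2-en-1-one F1 as both epimers at C4. Heating this metal-free compound in toluene at 110 °C should reopen it with the methoxy group rotating outward and the aryl group inward, so that 6π-closure gives naphthol 15, which is oxidised in the same flask with (NH4)2Ce(NO3)6 to 16.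

2. Step 10. Once both phenols are free, naphthazarin tautomerism makes C1' benzylic to an electron-rich ring, so acid may ionise the acyloxy group or add to the trisubstituted olefin. The fallback sets out from 16 and comes back at 20. The MOM ethers are cleaved first (TFA, CH2Cl2, 0 °C) while C1' still carries the non-ionising silyl ether, to give (S)-2-[1-(tert-butyldimethylsilyloxy)-4-methylpent-3-en-1-yl]-5,8-dihydroxynaphthalene-1,4-dione F2. HF·pyridine then gives alkannin F3. The ester is formed last with 18, DCC and catalytic DMAP, a known selective acylation of the side-chain hydroxyl because the two peri phenols are chelated to the quinone carbonyls.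

3. Step 3. The ruthenium carbene may be sequestered by the alkyne (enyne metathesis), or the exchange may stop short of the trisubstituted olefin. The fallback sets out from 4 and comes back at 6. Lemieux–Johnson cleavage of the vinyl group (OsO4 cat., NaIO4, 2,6-lutidine, dioxane/H2O) gives (S)-3-(tert-butyldimethylsilyloxy)-5-(trimethylsilyl)pent-4-ynal F4. A Wittig reaction with isopropylidenetriphenylphosphorane (from isopropyltriphenylphosphonium iodide and n-BuLi, THF, −78 °C → rt) then gives 6.

**Further compounds**

F1 | step 7 | 4-[2,5-bis(methoxymethoxy)phenyl]-2-[(S)-1-(tert-butyldimethylsilyloxy)-4-methylpent-3-en-1-yl]-4-methoxycyclobut-2-en-1-one (both epimers at C4) | CC(C)=CC[C@H](O[Si](C)(C)C(C)(C)C)C1=CC(OC)(c2cc(OCOC)ccc2OCOC)C1=O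
F2 | step 10 | (S)-2-[1-(tert-butyldimethylsilyloxy)-4-methylpent-3-en-1-yl]-5,8-dihydroxynaphthalene-1,4-dione | CC(C)=CC[C@H](O[Si](C)(C)C(C)(C)C)C1=CC(=O)c2c(O)ccc(O)c2C1=O
F3 | step 10 | alkannin, (S)-5,8-dihydroxy-2-(1-hydroxy-4-methylpent-3-en-1-yl)naphthalene-1,4-dione | CC(C)=CC[C@H](O)C1=CC(=O)c2c(O)ccc(O)c2C1=O
F4 | step 3 | (S)-3-(tert-butyldimethylsilyloxy)-5-(trimethylsilyl)pent-4-ynal | O=CC[C@H](O[Si](C)(C)C(C)(C)C)C#C[Si](C)(C)C
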